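## The problem

Numbering used throughout: ring carbons C1 to C9 (C1 carries the side chain, C2 the hydroxyl, C4 the methyl group, C8 and C9 the formyl groups, whose carbons are called C8a and C9a), C10 is the side-chain methine and C11 the acetoxymethyl carbon. The skeleton is a cyclonona-4,7-diene in which an (E)-trisubstituted C4=C5 alkene and a C7=C8 enal of cis ring geometry are separated by one methylene, so a strained medium ring holding a skipped diene has to be closed without moving either alkene. Four stereocentres must be set: C10, C1 and C9 are contiguous, and C2 sits beside C1 with only a methylene on its other side. C10 lies outside the ring and cannot be relayed dependably from a finished nine-membered ring, so the C10–C1–C9 triad is best fixed together and early; C2 then has to be decided by a reagent, since both carbons flanking C1 are branched. The C9 aldehyde is the most fragile group, because C9–H is α to one formyl group and allylic to the enal (epimerisation, migration of C7=C8 into conjugation); the primary acetate rules out hydride and organometallic reagents once it is in place, the homoprenyl alkene rules out ozone, and a free carbonyl at C8a or C9a near a free hydroxyl invites lactol formation. The enabling feature is that the triad is flanked by four oxidised carbons: C2 and C9a on the C1–C9 bond are the carbonyl and acetal carbons of a 5-alkoxybutenolide, while C11 on C10 and C8a on C8 are the two inner carbons of a diene whose termini are C10 and C8. A [4+2] cycloaddition therefore builds the triad on a temporary cyclohexene whose C11=C8a alkene is cleaved afterwards to return the two remaining oxidised carbons.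

## Retrosynthesis

Target 36 is traced to the ring compound 35, its C2 triethylsilyl ether and C9a dimethyl acetal. No skeletal bond is cut; the point is timing, because the C9 aldehyde should be released only in the last operation. The forward step must remove both masks under acid mild enough to leave C9 and the acetate alone.

Compound 35 is opened at C7=C8 to the acyclic aldehyde 34 (terminal vinyl group on C6, methylene on C8). Only this ring alkene has the cis ring geometry that ring-closing metathesis delivers in a nine-membered ring; cutting C4=C5 would ask the same reaction for an (E)-alkene. Closing C7=C8 by aldol condensation was set aside, because the C7 aldehyde it needs is β,γ-unsaturated and would enolise towards C6 before the C8 methylene does, closing the wrong bond or moving C4=C5. Compound 34 carries all four stereocentres on an open chain; the forward reaction has to close a strained skipped diene at high dilution, and the (E)-enal follows from the ring.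

The C8 methylene of 34 is removed by retro-α-methylenation to aldehyde 32, which goes back through alcohol 31 and bis-silyl ether 30 to the (2S)-alcohol 29. C2 is made planar in ketone 28: an addition to a C2 aldehyde under substrate control was judged unsafe, so the stereocentre is handed to a catalyst that only has to tell the branched C1 from the C3 methylene.

Ketone 28 is cut at C2–C3 (through hydroxy ketone 27 and β-keto sulfone 26) into lactone 20 and allylic sulfone 24. An allyl-metal form of the C3–C7 unit would bond through C5 and destroy the (E)-C4=C5 alkene, whereas the sulfonyl carbanion 25 bonds through C3. A lactone as electrophile stops at the ketone stage and releases the C11 hydroxyl, which is acetylated after the last organometallic step. The cut separates a compact stereotriad lactone from an achiral seven-carbon unit; the forward reaction must acylate at the α-carbon without enolising C1.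

Lactone 20 goes back through aldehyde 19, alcohol 18 and benzyl ether 17 to hydroxy lactone 16; the homoprenyl alkene is made by Wittig reaction only after ozone has been used. In 16 the C11 and C8a carbinol carbons are rejoined as the C11=C8a alkene of cyclohexene ester 13 (through diol ester 15 and ozonide 14). Both cleavage carbons emerge as primary alcohols and are told apart by position, not by a reagent: only the C11 hydroxyl is γ to the C2 ester and lactonises. The precursor 13 is a simple trisubstituted cyclohexene.

Ester acetal 13 is the methanolysis product of lactone acetal 12, which is cut across C10–C1 and C8–C9 into butenolide 5 and diene 11. This double cut removes a ring and three stereocentres at once and leaves an auxiliary-bearing dienophile and an achiral diene; building C10, C1 and C9 one by one on an open chain offers no comparable control element. The forward cycloaddition must be ortho-regioselective, endo, and anti to the menthyloxy group. The diene carries a benzyloxypropyl group, which survives acidic methanol and ozone and is removed by hydrogenolysis while no alkene is present.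

Butenolide 5 comes from racemic hydroxybutenolide 3 and (+)-menthol 4, and 3 from furfural 1 by photooxygenation through endoperoxide 2. Diene 11 comes from dienol 10 and ester 9, which arises by Johnson–Claisen rearrangement (ketene acetal 8) of penta-1,4-dien-3-ol 6 with triethyl orthoacetate 7. Sulfone 24 comes from chloride 23 and alcohol 22, whose (E)-alkene is set by allylic oxidation of 5-methylhexa-1,4-diene 21.

## Roads not taken

Alternative 1: Ireland–Claisen ring contraction, cutting C9–C1. A thirteen-membered allylic lactone A1 (ester oxygen on C11, C10=C1 alkene) would be converted into its silyl ketene acetal and rearranged to the cyclononadiene acid A2; C9–C1 forms as O–C11 breaks, leaving a C10=C11 methylene.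
- Merits: the medium ring arises by contraction of an unstrained macrocycle, and one ordered transition state sets C1 and C9 together.
- Weak points: C10 must be created afterwards by hydroboration of the exocyclic alkene with little facial bias. C9 is both α to the ester and allylic, so ketene acetal geometry is hard to fix, and chair against boat in a macrocycle is uncertain. A1 itself needs three defined alkenes and a macrolactonisation, and the acid must be brought down to the aldehyde. As formulated, A2 also carries the C2 silyloxy group in the configuration opposite to the target's, which adds an inversion.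
- Comparison: this road forms the ring more safely than any direct nine-membered closure, and ring-closing metathesis is the weakest step of the chosen plan. Against that the chosen plan sets C10, C1 and C9 from one acetal centre in a single, well-understood cycloaddition.

Alternative 2: Grob fragmentation, with the C4–C8 bond added in the retrosynthetic direction. The C8 alkoxide of the cis-fused bicyclic monotosylate A3 would fragment: C4–C8 breaks, C4=C5 forms, tosylate leaves, and cyclononenone A4 results.
- Merits: fragmentation is the most dependable route to (E)-cyclononenes, the alkene geometry is stereospecific, and the ring strain is paid for by the fragmentation itself.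
- Weak points: A3 needs six stereocentres, three of which (C4, C5, C8) are sacrificial. A4 lacks both C8a and the C7=C8 alkene, so the C8 ketone must be enolised towards C7 and not towards C9 (which would epimerise C9) and then homologated by one carbon.
- Comparison: safer for the ring and for C4=C5, but longer and heavier in stereochemical overhead. The chosen plan obtains C8a directly from the cleaved cyclohexene and never places a ketone next to C9.

Key step: step 6

Assumption: the target is taken as the open hydroxy dialdehyde drawn; the C2 hydroxyl and the C9 formyl group are trans about C1, so a bridged five-membered lactol is not expected to compete.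
Assumption: 5-methylhexa-1,4-diene (21) is taken as a purchasable diene.

## Steps

Step 1
Reactants: 1 furfural
Product: 3 5-hydroxyfuran-2(5H)-one (racemic), via furfural endoperoxide 2 (not isolated)
Conditions: O2, hν, rose bengal disodium salt (C20H2Cl4I4Na2O5, cat.), MeOH, 20 °C
Reagents that add atoms: oxygen, O=O
Why: Sensitised photooxygenation; singlet oxygen adds [4+2] across the furan and methanolysis of endoperoxide 2 expels the formyl group as methyl formate. The product is racemic and its acetal centre is labile, which step 2 uses.

Step 2
Reactants: 3 5-hydroxyfuran-2(5H)-one; 4 (+)-menthol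
Product: 5 (5S)-5-[(1S,2R,5S)-menthyloxy]furan-2(5H)-one
Conditions: TsOH·H2O (cat.), toluene, 110 °C, water removed; crystallisation from petroleum ether, mother liquor re-equilibrated with acid
Reagents that add atoms: none
Why: Acid-catalysed acetalisation of the pseudo-acid; the acetal centre equilibrates under the acid and the (5S)-configured acetal of the (+)-menthyl series (mirror image of the crystalline acetal of the (−)-menthol series) is expected to crystallise, which fixes the future C9a.

Step 3
Reactants: 6 penta-1,4-dien-3-ol; 7 triethyl orthoacetate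
Product: 9 ethyl (4E)-hepta-4,6-dienoate, via ketene acetal 8 (not isolated)
Conditions: EtCO2H (cat.), 140 °C, EtOH distilled off
Reagents that add atoms: none
Why: Johnson–Claisen rearrangement; the chair transition state with the vinyl group equatorial should give the (E)-alkene of the conjugated diene.

Step 4
Reactants: 9 ethyl (4E)-hepta-4,6-dienoate
Product: 10 (4E)-hepta-4,6-dien-1-ol
Conditions: LiAlH4, Et2O, 0 °C
Reagents that add atoms: none
Why: Hydride reduction of the ester; the isolated diene is not touched.

Step 5
Reactants: 10 (4E)-hepta-4,6-dien-1-ol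
Product: 11 (E)-[(hepta-4,6-dien-1-yloxy)methyl]benzene
Conditions: NaH, BnBr, Bu4NI (cat.), THF, 0 to 20 °C
Reagents that add atoms: benzyl bromide, BrCc1ccccc1
Why: Williamson ether synthesis; the benzyl ether survives the acidic methanol of step 7 and the ozone of step 8 and is removed in step 10 while no alkene is present.

Step 6
Reactants: 5 (5S)-5-[(1S,2R,5S)-menthyloxy]furan-2(5H)-one; 11 (E)-[(hepta-4,6-dien-1-yloxy)methyl]benzene
Product: 12 all-cis adduct (3S,3aS,7R,7aR)-7-[3-(benzyloxy)propyl]-3-[(1S,2R,5S)-menthyloxy]-3a,4,7,7a-tetrahydro-2-benzofuran-1(3H)-one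
Conditions: toluene, 2,6-di-tert-butyl-4-methylphenol (cat.), 120 °C, sealed tube, 11 in threefold excess
Reagents that add atoms: none
Why: Thermal, concerted but asynchronous [4+2] cycloaddition of normal electron demand (diene HOMO, butenolide LUMO); the closest known reaction type is the Diels–Alder reaction of 5-alkoxy-2(5H)-furanones with acyclic dienes. One ring closes, the cyclohexene, by suprafacial union of the diene termini C10 and C8 with C1 and C9, which leaves it cis-fused to the lactone. C9 is controlled by the acetal stereocentre C9a, because the diene adds to the face anti to the menthyloxy group. C1 follows from the cis geometry of the dienophile. C10 follows from the endo transition state (lactone carbonyl under the diene) together with the (E)-geometry of the diene, which places the side chain cis to C2 and C9a. The step needs ortho regiochemistry, endo topology and anti facial selectivity. Regiochemistry is secured electronically (largest HOMO coefficient at the unsubstituted terminus C8, largest LUMO coefficient at the β-carbon C9) and sterically (the substituted terminus avoids the acetal-bearing β-position). Excess diene and a radical inhibitor offset the low reactivity of an alkyl-substituted diene.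

Step 7
Reactants: 12 all-cis adduct
Product: 13 methyl (1R,2R,6S)-2-[3-(benzyloxy)propyl]-6-(dimethoxymethyl)cyclohex-3-ene-1-carboxylate
Conditions: HC(OMe)3, MeOH, TsOH·H2O (cat.), 50 °C
Reagents that add atoms: methanol, CO; trimethyl orthoformate, COC(OC)OC
Why: Acid-catalysed transacetalisation and ring opening of the pseudo-ester to the normal ester and dimethyl acetal, driven by the orthoformate as water scavenger. No free aldehyde is formed, so C9 should keep its configuration, and (+)-menthol is recovered.

Step 8
Reactants: 13 methyl ester dimethyl acetal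
Product: 16 hydroxy lactone (3R,4S)-4-[3-(benzyloxy)propyl]-3-[(2S)-4-hydroxy-1,1-dimethoxybutan-2-yl]oxolan-2-one, via ozonide 14 (not isolated), via dihydroxy ester 15 (not isolated)
Conditions: O3, CH2Cl2, −78 °C (indicator end-point); then MeOH, NaBH4, −78 to 20 °C
Reagents that add atoms: ozone, [O-][O+]=O
Why: Ozonolysis with reductive work-up cleaves the temporary C11=C8a alkene to two primary alcohols. Under the basic work-up only the C11 hydroxyl, γ to the C2 ester, should close the five-membered lactone (preferred kinetically and thermodynamically over the six-membered lactone from the C8a hydroxyl), which differentiates the two ends; the stereocentres are not touched.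

Step 9
Reactants: 16 hydroxy lactone
Product: 17 triethylsilyl ether (3R,4S)-4-[3-(benzyloxy)propyl]-3-{(2S)-1,1-dimethoxy-4-[(triethylsilyl)oxy]butan-2-yl}oxolan-2-one
Conditions: TESCl, imidazole, CH2Cl2, 0 °C
Reagents that add atoms: chlorotriethylsilane, CC[Si](Cl)(CC)CC
Why: Silylation of the only free hydroxyl under non-acidic conditions, which keeps the C8a oxygen from cyclising onto the neighbouring acetal.

Step 10
Reactants: 17 triethylsilyl ether
Product: 18 primary alcohol (3R,4S)-3-{(2S)-1,1-dimethoxy-4-[(triethylsilyl)oxy]butan-2-yl}-4-(3-hydroxypropyl)oxolan-2-one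
Conditions: H2 (1 atm), Pd/C, EtOAc, 20 °C
Reagents that add atoms: none
Why: Hydrogenolysis of the benzyl ether; the molecule holds no alkene at this stage, and lactone, acetal and silyl ether are inert in a neutral solvent.

Step 11
Reactants: 18 primary alcohol
Product: 19 aldehyde (3R,4S)-3-{(2S)-1,1-dimethoxy-4-[(triethylsilyl)oxy]butan-2-yl}-4-(3-oxopropyl)oxolan-2-one
Conditions: Dess–Martin periodinane, NaHCO3, CH2Cl2, 0 to 20 °C
Reagents that add atoms: none
Why: Buffered Dess–Martin oxidation of a primary alcohol; acetal and silyl ether tolerate the buffered medium.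

Step 12
Reactants: 19 aldehyde
Product: 20 homoprenyl lactone (3R,4S)-3-{(2S)-1,1-dimethoxy-4-[(triethylsilyl)oxy]butan-2-yl}-4-(4-methylpent-3-en-1-yl)oxolan-2-one
Conditions: iPrPPh3I, n-BuLi, THF, 0 °C; then 19, −78 to 0 °C
Reagents that add atoms: isopropyltriphenylphosphonium iodide, CC(C)[P+](c1ccccc1)(c1ccccc1)c1ccccc1.[I-]
Why: Wittig olefination with the non-stabilised isopropylidene ylide; the aldehyde reacts far faster than the lactone and no alkene geometry arises.

Step 13
Reactants: 21 5-methylhexa-1,4-diene
Product: 22 (2E)-2-methylhexa-2,5-dien-1-ol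
Conditions: SeO2 (cat.), t-BuOOH, CH2Cl2, 0 to 20 °C
Reagents that add atoms: tert-butyl hydroperoxide, CC(C)(C)OO
Why: Selenium dioxide allylic oxidation (ene reaction, then [2,3] shift) attacks the (E)-methyl group at the more substituted end of the trisubstituted alkene, which sets the (E)-geometry of the future C4=C5; the monosubstituted alkene is much less reactive.

Step 14
Reactants: 22 (2E)-2-methylhexa-2,5-dien-1-ol
Product: 23 (2E)-1-chloro-2-methylhexa-2,5-diene
Conditions: MsCl, LiCl, 2,4,6-collidine, DMF, 0 °C
Reagents that add atoms: lithium chloride, [Li+].[Cl-]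
Why: The mesylate formed in situ is displaced by chloride in an SN2 reaction, a standard way to primary allylic chlorides without allylic transposition or loss of alkene geometry.

Step 15
Reactants: 23 (2E)-1-chloro-2-methylhexa-2,5-diene
Product: 24 {[(2E)-2-methylhexa-2,5-dien-1-yl]sulfonyl}benzene
Conditions: PhSO2Na, DMF, 20 °C
Reagents that add atoms: sodium benzenesulfinate, [Na+].[O-]S(=O)c1ccccc1
Why: S-Alkylation of the sulfinate by SN2 displacement at the primary allylic carbon.

Step 16
Reactants: 20 homoprenyl lactone; 24 {[(2E)-2-methylhexa-2,5-dien-1-yl]sulfonyl}benzene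
Product: 26 β-keto sulfone (C3 epimers; C11 hydroxyl free), via lithiated sulfone 25 (not isolated)
Conditions: 24 (2.2 equiv), n-BuLi, THF, −78 °C; then 20, −78 to −20 °C
Reagents that add atoms: none
Why: Claisen-type acylation of the α-sulfonyl allyl carbanion by the lactone; bonding through the α-carbon forms C2–C3 and keeps the (E)-C4=C5 alkene. The second equivalent of 25 deprotonates the β-keto sulfone, which prevents over-addition, and the carbanion is too weak a base to enolise the lactone at C1.

Step 17
Reactants: 26 β-keto sulfone
Product: 27 hydroxy ketone (C2 ketone with C3 methylene; C11 hydroxyl free)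
Conditions: SmI2, THF/MeOH, −78 °C
Reagents that add atoms: none
Why: Reductive desulfonylation of a β-keto sulfone by electron transfer from divalent samarium; kinetic protonation of the enolate at C3 by methanol should keep C4=C5 out of conjugation and leave C1 untouched.

Step 18
Reactants: 27 hydroxy ketone
Product: 28 acetoxy ketone
Conditions: Ac2O, pyridine, CH2Cl2, 0 °C
Reagents that add atoms: acetic anhydride, CC(=O)OC(C)=O
Why: Acetylation of the only free hydroxyl, placed directly after the last organometallic step so that the ester is never exposed to carbanions.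

Step 19
Reactants: 28 acetoxy ketone
Product: 29 (2S)-alcohol
Conditions: (R)-1-methyl-3,3-diphenyltetrahydro-1H,3H-pyrrolo[1,2-c][1,3,2]oxazaborole, catecholborane, toluene, −78 °C
Reagents that add atoms: none
Why: Corey–Bakshi–Shibata reduction; the catalyst differentiates the branched C1 side (large) from the C3 methylene (small), and the (R)-catalyst should give the (2S)-alcohol, in the same sense as it gives (S)-carbinols from aryl methyl ketones. Catecholborane does not hydroborate the alkenes or reduce the acetate at this temperature.

Step 20
Reactants: 29 (2S)-alcohol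
Product: 30 bis(triethylsilyl) ether
Conditions: TESCl, imidazole, 4-(dimethylamino)pyridine (cat.), DMF, 20 °C
Reagents that add atoms: chlorotriethylsilane, CC[Si](Cl)(CC)CC
Why: Silylation of the secondary alcohol, so that the C8a aldehyde made in step 22 cannot form a six-membered lactol that would be oxidised further.

Step 21
Reactants: 30 bis(triethylsilyl) ether
Product: 31 primary alcohol (C8a hydroxyl free)
Conditions: HF·pyridine, pyridine, THF, 0 °C
Reagents that add atoms: none
Why: Selective desilylation; the unhindered primary silyl ether is cleaved well before the secondary one flanked by C1, and buffered fluoride avoids the protic acid that would cyclise the γ-hydroxy acetal.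

Step 22
Reactants: 31 primary alcohol
Product: 32 aldehyde (C8a formyl group, C8 methylene)
Conditions: Dess–Martin periodinane, NaHCO3, CH2Cl2, 0 °C
Reagents that add atoms: none
Why: Buffered Dess–Martin oxidation; the stereocentre C9 is β to the new aldehyde and is not at risk.

Step 23
Reactants: 32 aldehyde
Product: 34 α-methylene aldehyde, via Mannich base 33 (not isolated)
Conditions: CH2=NMe2+ I− (Eschenmoser's salt), Et3N, CH2Cl2, 20 °C
Reagents that add atoms: N,N-dimethylmethyleneiminium iodide, C=[N+](C)C.[I-]
Why: Mannich reaction at C8 followed by β-elimination of dimethylamine (α-methylenation); C8 is the only enolisable position next to a free carbonyl group, and the new carbon is C7.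

Step 24
Reactants: 34 α-methylene aldehyde
Product: 35 nine-membered enal (C2 triethylsilyl ether, C9a dimethyl acetal)
Conditions: RuCl2(H2IMes)(=CH-C6H4-2-OiPr) (second-generation Hoveyda–Grubbs catalyst, 10 mol%), 1,4-benzoquinone (cat.), toluene (1 mM), 80 °C
Reagents that add atoms: none
Why: Ring-closing metathesis; the ruthenium alkylidene loads at the terminal vinyl group and closes onto the 1,1-disubstituted enal alkene with loss of ethylene. In a nine-membered ring that already holds the (E)-C4=C5 alkene only the ring-cis C7=C8 alkene is attainable, and that is the (E)-enal of the target.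

Step 25
Reactants: 35 nine-membered enal
Product: 36 target, (2S)-2-[(1R,2S,4E,7E,9R)-8,9-diformyl-2-hydroxy-4-methylcyclonona-4,7-dien-1-yl]-6-methylhept-5-en-1-yl acetate
Conditions: HCl (0.5 M aq.), THF, 0 °C
Reagents that add atoms: water, O
Why: Acid hydrolysis removes the triethylsilyl ether and the dimethyl acetal in one operation; cold dilute acid is chosen so that the acetate, the C9 configuration and the position of C7=C8 should survive.

## Compound list

1 | furfural | O=Cc1ccco1 | starting material
2 | furfural endoperoxide (2,3,7-trioxabicyclo[2.2.1]hept-5-ene-1-carbaldehyde, racemic) | O=CC12OOC(C=C1)O2 | intermediate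
3 | 5-hydroxyfuran-2(5H)-one (racemic) | O=C1C=CC(O)O1 | intermediate
4 | (+)-menthol, (1S,2R,5S) | CC(C)[C@H]1CC[C@H](C)C[C@@H]1O | starting material
5 | (5S)-5-[(1S,2R,5S)-menthyloxy]furan-2(5H)-one | O=C1C=C[C@@H](O[C@H]2C[C@@H](C)CC[C@@H]2C(C)C)O1 | intermediate
6 | penta-1,4-dien-3-ol | C=CC(O)C=C | starting material
7 | triethyl orthoacetate | CCOC(C)(OCC)OCC | starting material
8 | ketene acetal, 3-[(1-ethoxyethenyl)oxy]penta-1,4-diene | C=CC(OC(=C)OCC)C=C | intermediate
9 | ethyl (4E)-hepta-4,6-dienoate | CCOC(=O)CC/C=C/C=C | intermediate
10 | (4E)-hepta-4,6-dien-1-ol | OCCC/C=C/C=C | intermediate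
11 | (E)-[(hepta-4,6-dien-1-yloxy)methyl]benzene | C=C/C=C/CCCOCc1ccccc1 | intermediate
12 | all-cis adduct, (3S,3aS,7R,7aR)-7-[3-(benzyloxy)propyl]-3-[(1S,2R,5S)-menthyloxy]-3a,4,7,7a-tetrahydro-2-benzofuran-1(3H)-one | C1=C[C@@H](CCCOCc2ccccc2)[C@H]2C(=O)O[C@H](O[C@H]3C[C@@H](C)CC[C@@H]3C(C)C)[C@H]2C1 | intermediate
13 | methyl (1R,2R,6S)-2-[3-(benzyloxy)propyl]-6-(dimethoxymethyl)cyclohex-3-ene-1-carboxylate | C1=C[C@@H](CCCOCc2ccccc2)[C@@H](C(=O)OC)[C@@H](C(OC)OC)C1 | intermediate
14 | ozonide of 13 (1,2,4-trioxolane bridging C11 and C8a, mixture at these two carbons; C1, C9, C10 as in 13) | COC(=O)[C@H]1[C@@H](C(OC)OC)CC2OOC(O2)[C@H]1CCCOCc1ccccc1 | intermediate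
15 | dihydroxy ester (C11 and C8a hydroxymethylene groups, C2 methyl ester; C1, C9, C10 as in 13) | COC(=O)[C@@H]([C@H](CCO)C(OC)OC)[C@@H](CO)CCCOCc1ccccc1 | intermediate
16 | (3R,4S)-4-[3-(benzyloxy)propyl]-3-[(2S)-4-hydroxy-1,1-dimethoxybutan-2-yl]oxolan-2-one | O=C1OC[C@@H](CCCOCc2ccccc2)[C@@H]1[C@H](CCO)C(OC)OC | intermediate
17 | (3R,4S)-4-[3-(benzyloxy)propyl]-3-{(2S)-1,1-dimethoxy-4-[(triethylsilyl)oxy]butan-2-yl}oxolan-2-one | O=C1OC[C@@H](CCCOCc2ccccc2)[C@@H]1[C@H](CCO[Si](CC)(CC)CC)C(OC)OC | intermediate
18 | (3R,4S)-3-{(2S)-1,1-dimethoxy-4-[(triethylsilyl)oxy]butan-2-yl}-4-(3-hydroxypropyl)oxolan-2-one | O=C1OC[C@@H](CCCO)[C@@H]1[C@H](CCO[Si](CC)(CC)CC)C(OC)OC | intermediate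
19 | (3R,4S)-3-{(2S)-1,1-dimethoxy-4-[(triethylsilyl)oxy]butan-2-yl}-4-(3-oxopropyl)oxolan-2-one | O=C1OC[C@@H](CCC=O)[C@@H]1[C@H](CCO[Si](CC)(CC)CC)C(OC)OC | intermediate
20 | (3R,4S)-3-{(2S)-1,1-dimethoxy-4-[(triethylsilyl)oxy]butan-2-yl}-4-(4-methylpent-3-en-1-yl)oxolan-2-one | O=C1OC[C@@H](CCC=C(C)C)[C@@H]1[C@H](CCO[Si](CC)(CC)CC)C(OC)OC | intermediate
21 | 5-methylhexa-1,4-diene | CC(C)=CCC=C | starting material
22 | (2E)-2-methylhexa-2,5-dien-1-ol | C=CC/C=C(\C)CO | intermediate
23 | (2E)-1-chloro-2-methylhexa-2,5-diene | C=CC/C=C(\C)CCl | intermediate
24 | {[(2E)-2-methylhexa-2,5-dien-1-yl]sulfonyl}benzene | C=CC/C=C(\C)CS(=O)(=O)c1ccccc1 | intermediate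
25 | lithiated sulfone (lithium on the sulfonyl-bearing carbon of 24, (E)-alkene kept) | [Li]C(S(=O)(=O)c1ccccc1)/C(C)=C/CC=C | intermediate
26 | β-keto sulfone: C1 methine bearing the C10 arm CH(CH2OH)(homoprenyl), the acyl arm C(=O)–CH(SO2Ph)–C(CH3)=CH–CH2–CH=CH2 with (E)-alkene, and the C9 arm CH[CH(OMe)2](CH2CH2OSiEt3); C3 epimers; C1, C9, C10 as in 20 | OC[C@@H](CCC=C(C)C)[C@@H](C(=O)C(/C(C)=C/CC=C)S(=O)(=O)c1ccccc1)[C@H](CCO[Si](CC)(CC)CC)C(OC)OC | intermediate
27 | hydroxy ketone: as 26 with the sulfonyl group replaced by hydrogen (C3 methylene) | OC[C@@H](CCC=C(C)C)[C@@H](C(=O)C/C(C)=C/CC=C)[C@H](CCO[Si](CC)(CC)CC)C(OC)OC | intermediate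
28 | acetoxy ketone: C11 acetate of 27 | CC(=O)OC[C@@H](CCC=C(C)C)[C@@H](C(=O)C/C(C)=C/CC=C)[C@H](CCO[Si](CC)(CC)CC)C(OC)OC | intermediate
29 | (2S)-alcohol: 28 with the C2 ketone reduced to the (S)-carbinol | CC(=O)OC[C@@H](CCC=C(C)C)[C@@H]([C@@H](O)C/C(C)=C/CC=C)[C@H](CCO[Si](CC)(CC)CC)C(OC)OC | intermediate
30 | bis(triethylsilyl) ether: C2 triethylsilyl ether of 29 | CC(=O)OC[C@@H](CCC=C(C)C)[C@@H]([C@@H](O[Si](CC)(CC)CC)C/C(C)=C/CC=C)[C@H](CCO[Si](CC)(CC)CC)C(OC)OC | intermediate
31 | primary alcohol: 30 with the C8a hydroxyl free | CC(=O)OC[C@@H](CCC=C(C)C)[C@@H]([C@@H](O[Si](CC)(CC)CC)C/C(C)=C/CC=C)[C@H](CCO)C(OC)OC | intermediate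
32 | aldehyde: 31 oxidised at C8a | CC(=O)OC[C@@H](CCC=C(C)C)[C@@H]([C@@H](O[Si](CC)(CC)CC)C/C(C)=C/CC=C)[C@H](CC=O)C(OC)OC | intermediate
33 | Mannich base: 32 with a dimethylaminomethyl group on C8 (C8 epimers) | CC(=O)OC[C@@H](CCC=C(C)C)[C@@H]([C@@H](O[Si](CC)(CC)CC)C/C(C)=C/CC=C)[C@H](C(CN(C)C)C=O)C(OC)OC | intermediate
34 | α-methylene aldehyde: 32 with a methylene group (C7) on C8 | CC(=O)OC[C@@H](CCC=C(C)C)[C@@H]([C@@H](O[Si](CC)(CC)CC)C/C(C)=C/CC=C)[C@H](C(=C)C=O)C(OC)OC | intermediate
35 | nine-membered enal: the target with C2–OH as triethylsilyl ether and the C9 formyl group as dimethyl acetal | CC(=O)OC[C@@H](CCC=C(C)C)[C@H]1[C@@H](O[Si](CC)(CC)CC)C/C(C)=C/C/C=C(/C=O)[C@@H]1C(OC)OC | intermediate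
36 | (2S)-2-[(1R,2S,4E,7E,9R)-8,9-diformyl-2-hydroxy-4-methylcyclonona-4,7-dien-1-yl]-6-methylhept-5-en-1-yl acetate | CC(=O)OC[C@@H](CCC=C(C)C)[C@H]1[C@@H](O)C/C(C)=C/C/C=C(/C=O)[C@@H]1C=O | target

## Step count and risk

Total: 25 steps. Longest linear sequence: 20 steps (steps 3 to 12 and 16 to 25, from penta-1,4-dien-3-ol 6).

Step 6 (key step). The alkyl-substituted diene is only weakly activated, so slow cycloaddition with competing diene polymerisation, or incomplete regio- and endo selectivity, is the likely failure. The fallback keeps the two bonds and the ring but activates the diene; it sets out from butenolide 5 and returns at adduct 12. (E)-7-(Benzyloxy)hept-3-en-2-one F1 (from purchasable 4-(benzyloxy)butanal and 1-(triphenylphosphoranylidene)propan-2-one) would be silylated (Et3SiOTf, Et3N) to the 2-silyloxy diene F2. Its donor on the carbon next to C8 reinforces the regiochemistry and raises the rate, and cycloaddition with 5 should give the silyl enol ether adduct F3. Conversion into the enol triflate F4 (CsF, PhNTf2) and reduction with Pd(OAc)2, PPh3, HCO2H and Bu3N would then give 12.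

Step 24. Closure onto a hindered, electron-poor 1,1-disubstituted alkene is slow, so intermolecular metathesis at the terminal vinyl group (oligomerisation) or engagement of the homoprenyl alkene may win. The fallback moves the ring closure to the reduced oxidation level, where a free allylic hydroxyl assists metathesis at the neighbouring alkene; it sets out from 34 and returns at 35. Reduction with NaBH4 (MeOH, −20 °C) would give the allylic alcohol F5, metathesis with the same ruthenium catalyst the cyclic allylic alcohol F6, and MnO2 would restore the enal 35.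

Step 7. The ring opening may stop at acetal exchange without opening the lactone, or forcing acid may epimerise C9 through the enol ether. The fallback separates removal of the auxiliary from acetal formation; it sets out from 12 and returns at 13. Aqueous acid hydrolysis of the menthyl acetal would give the hydroxy lactone F7, neutral esterification with Me3SiCHN2 in MeOH the open aldehyde ester F8, and acetalisation with HC(OMe)3 and TsOH·H2O at 0 °C would give 13.

Step 16. Addition of a branched carbanion to a hindered lactone carbonyl may be slow, and bonding through the γ-carbon or drift of C4=C5 into conjugation in the β-keto sulfone would erode the (E)-alkene. The fallback joins the fragments at the aldehyde oxidation level; it sets out from 20 (and chloride 23) and returns at 28. DIBAL at −78 °C would give the lactol F9. The allylbarium reagent from 23 (BaI2, lithium biphenylide) adds through its α-carbon with retention of alkene geometry and should give the diol F10 as C2 epimers. Selective acetylation of the primary hydroxyl (AcCl, 2,4,6-collidine, −78 °C) would give the monoacetate F11, and Dess–Martin oxidation the ketone 28.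

Step 19. The substrate's own facial bias may oppose the catalyst, giving poor selectivity at C2. The fallback gives up catalyst control for separation and recycling; it sets out from 28 and returns at 29. Reduction with NaBH4 would give 29 together with the (2R)-epimer F12; after chromatographic separation F12 would be oxidised back to 28 with Dess–Martin periodinane and resubmitted.

Step 25. Once the C9 aldehyde is free, protic acid may epimerise C9, move C7=C8 into conjugation or start to cleave the acetate. The fallback unmasks the two groups separately without aqueous mineral acid; it sets out from 35 and returns at 36. Et3SiOTf with 2,4,6-collidine, then water, should cleave the dimethyl acetal alone and give the silyl-protected dialdehyde F13; buffered HF·pyridine would then remove the silyl ether to give 36.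

## Further compounds

F1 | step 6 | (E)-7-(benzyloxy)hept-3-en-2-one | CC(=O)/C=C/CCCOCc1ccccc1
F2 | step 6 | {[(3E)-7-(benzyloxy)hepta-1,3-dien-2-yl]oxy}triethylsilane | C=C(O[Si](CC)(CC)CC)/C=C/CCCOCc1ccccc1
F3 | step 6 | silyl enol ether adduct (12 with a triethylsilyloxy group on C8a) | CC[Si](CC)(CC)OC1=C[C@@H](CCCOCc2ccccc2)[C@H]2C(=O)O[C@H](O[C@H]3C[C@@H](C)CC[C@@H]3C(C)C)[C@H]2C1
F4 | step 6 | enol triflate (12 with a trifluoromethanesulfonyloxy group on C8a) | O=S(=O)(OC1=C[C@@H](CCCOCc2ccccc2)[C@H]2C(=O)O[C@H](O[C@H]3C[C@@H](C)CC[C@@H]3C(C)C)[C@H]2C1)C(F)(F)F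
F5 | step 24 | allylic alcohol (34 with the formyl group reduced to hydroxymethyl) | CC(=O)OC[C@@H](CCC=C(C)C)[C@@H]([C@@H](O[Si](CC)(CC)CC)C/C(C)=C/CC=C)[C@H](C(=C)CO)C(OC)OC
F6 | step 24 | cyclic allylic alcohol (35 with the C8 formyl group as hydroxymethyl) | CC(=O)OC[C@@H](CCC=C(C)C)[C@H]1[C@@H](O[Si](CC)(CC)CC)C/C(C)=C/C/C=C(/CO)[C@@H]1C(OC)OC
F7 | step 7 | hydroxy lactone (12 with the menthyloxy group replaced by hydroxyl, anomers) | C1=C[C@@H](CCCOCc2ccccc2)[C@H]2C(=O)OC(O)[C@H]2C1
F8 | step 7 | methyl (1R,2R,6S)-2-[3-(benzyloxy)propyl]-6-formylcyclohex-3-ene-1-carboxylate | C1=C[C@@H](CCCOCc2ccccc2)[C@@H](C(=O)OC)[C@@H](C=O)C1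
F9 | step 16 | lactol (20 with the lactone carbonyl reduced to the hemiacetal, anomers) | OC1OC[C@@H](CCC=C(C)C)[C@@H]1[C@H](CCO[Si](CC)(CC)CC)C(OC)OC
F10 | step 16 | diol (27 with the C2 ketone as carbinol, C2 epimers) | OC[C@@H](CCC=C(C)C)[C@@H](C(O)C/C(C)=C/CC=C)[C@H](CCO[Si](CC)(CC)CC)C(OC)OC
F11 | step 16 | monoacetate (C11 acetate of F10, C2 epimers) | CC(=O)OC[C@@H](CCC=C(C)C)[C@@H](C(O)C/C(C)=C/CC=C)[C@H](CCO[Si](CC)(CC)CC)C(OC)OC
F12 | step 19 | (2R)-epimer of 29 | CC(=O)OC[C@@H](CCC=C(C)C)[C@@H]([C@H](O)C/C(C)=C/CC=C)[C@H](CCO[Si](CC)(CC)CC)C(OC)OC
F13 | step 25 | silyl-protected dialdehyde (36 as its C2 triethylsilyl ether) | CC(=O)OC[C@@H](CCC=C(C)C)[C@H]1[C@@H](O[Si](CC)(CC)CC)C/C(C)=C/C/C=C(/C=O)[C@@H]1C=O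
A1 | alternative 1 | thirteen-membered allylic lactone | O=C1C/C(COCc2ccc(OC)cc2)=C\C/C=C(C)/C[C@@H](O[Si](C)(C)C(C)(C)C)/C=C(CCC=C(C)C)/CO1
A2 | alternative 1 | cyclononadiene carboxylic acid with a 1,1-disubstituted alkene on C1 | C=C(CCC=C(C)C)[C@H]1[C@H](O[Si](C)(C)C(C)(C)C)C/C(C)=C/C/C=C(/COCc2ccc(OC)cc2)[C@@H]1C(=O)O
A3 | alternative 2 | cis-fused bicyclic 5-tosyloxy-8-ol | CC(C)(C)[Si](C)(C)OC[C@@H](CCC=C(C)C)[C@H]1[C@@H](O[Si](C)(C)C(C)(C)C)C[C@@]2(C)[C@H](OS(=O)(=O)c3ccc(C)cc3)CC[C@@]2(O)[C@@H]1C(OC)OC
A4 | alternative 2 | (E)-cyclononenone with a C8 ketone | CC(C)(C)[Si](C)(C)OC[C@@H](CCC=C(C)C)[C@H]1[C@@H](O[Si](C)(C)C(C)(C)C)C/C(C)=C/CCC(=O)[C@@H]1C(OC)OC
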